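I decide to follow one molecule of Q and to ask where it is likely to be found.

    Q + D + X ⇌ X + G (K1 = 270 L mol⁻¹, k1 = 56.1 L² mol⁻² s⁻¹)
    L ⇌ D, rate k2*(csat - [D]) (k2 = 0.0251 s⁻¹, csat = 3.4 mM)

Q 0.050 M; L 3.4 mM (held); X 7.5 mM; time 3.0 h

- how much G there is at 3.0 h, in percent of the Q charged
- amount of G if the flask were left three thousand times as long, in percent of the Q charged

- at the start none of D is dissolved
- run time (flask): 3.0 h

Write q for the fraction of the charged Q that is still Q and g for the fraction that is G; together they make up the whole charge.

*What can the molecule do?* It can hop from Q to G and back, and both hops go through X.

*How does it choose?* The forward hop goes with the rate constant times X times D, the backward hop with the same constant times X over the equilibrium constant. X multiplies both and cancels, so the ratio of the hops is the equilibrium constant times D.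

*And D at the end?* The transfer from L stops when D reaches saturation, 3.4 mM. So g/q at rest is the equilibrium constant times the saturation level, the fork odds 0.918, and g is odds over one plus odds, 47.9%.

*But that is 23.9 mM of G through a solution holding 3.4 mM of D. Doesn't D run short?* The need is larger, but L is held, so D is refilled as it goes. The refill is fastest with D empty, 5.12 mM min⁻¹, and at that rate the passage takes 4.67 min.

*Is the time enough?* With D at saturation, q relaxes in a pseudo-first-order way with time constant 5.58 min. Both times together are far shorter than the run, so I commit to 47.9% for both questions.

The forecast gives 47.9% (47% to 48.5%) at the asked time and 47.9% (47.5% to 48.3%) for the long wait, holding that “3 h is already fully equilibrated and waiting longer changes nothing”.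

The simulation gives 47.9% and 47.9%, the share that the odds 0.918 give. In this flask the conversion ran while the transfer from L refilled D: their turnovers have their midpoints at 0.120 h and 0.110 h, and D read 0.00310 M at 0.300 h. By 1.50 h D stood at 0.00340 M and G at 47.9%, and up to the asked time the shares moved by 0 percentage points. The odds contain no charge of Q, so they put the neighbouring flask with 0.20 M of Q, the time and all else held, at the same 47.9%, and that neighbour reads 47.9% of its Q as G at 3.00 h.

The rate constants were drawn at random within sensible limits; what happens was integrated by code.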